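Abbreviations: TBS = tert-butyldimethylsilyl, TMS = trimethylsilyl. Carbocycle locants follow the target: C1 quaternary carbon, C2 the CH bearing the oxymethyl arm, C3(CH3)=C4H, C5 the CH bearing isopropenyl, C6 the methylene. Coumarin positions are named as such.

## Analysis of the target

The molecule is a 7-oxygenated coumarin (2H-chromen-2-one) joined through an O–CH2 link to a cyclohexene in which five of the six ring carbons are substituted. C1 carries a methyl group and a 2-carboxyethyl chain, C2 the aryloxymethyl arm, C3 a methyl group on the C3=C4 alkene, and C5 an isopropenyl group. There are three stereocentres, (1R,2R,5S). The oxymethyl arm on C2, the acid chain on C1 and the isopropenyl group on C5 lie on one face and the C1 methyl on the other; C1 and C2 are adjacent (quaternary next to tertiary), and C5 is 1,3 to C1 and 1,4 to C2. Sensitive groups are the coumarin lactone and its enoate (hydroxide, alkoxides, cuprates, hydrides), the doubly allylic C5–H of the skipped diene, the acid-labile 1,1-disubstituted alkene and the free acid. The difficulty is to build the contiguous quaternary/tertiary array with the correct relation to the remote C5 centre and then to attach the aryl ether at a β-branched methylene next to the quaternary carbon, where substitution at carbon is slow, all without exposing the coumarin to the reagents the carbocycle needs. The strategy rests on one feature: coumarin C4 is para (through C4a) to the ether oxygen on C7. As a formyl carbon on a benzene ring it first activates a para C–F bond for aryl–oxygen bond formation and then becomes the acceptor of an intramolecular Horner–Wadsworth–Emmons reaction that forms the coumarin C3=C4 bond and closes the pyranone ring.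

## Retrosynthetic reasoning

**28 to 25.** The carboxyl group is taken back to primary alcohol 26 and that to its TBS ether 25. No skeletal bond is cut. The gain is a chain terminus that is inert to organometallic reagents and strong bases throughout. Forward, fluoride must free the alcohol and a nitroxyl-mediated oxidation must raise it to the acid (through aldehyde 27) without touching the two alkenes or the coumarin.

**25 to 24 (key disconnection).** The coumarin C3=C4 double bond is cut, which opens the pyranone to aryl phosphonoacetate 24 with an ortho formyl group. Cutting here, and not at the lactone C–O bond or at the O–CH2 ether, means the heterocycle is made last under mild amine base, and the formyl group that is needed anyway has a second use one stage earlier. Forward, the phosphonate carbanion must condense with the neighbouring aldehyde faster than the aryl ester is cleaved.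

**24 to 22 and 23.** The aryl ester C–O bond is cut to salicylaldehyde 22 and phosphonoacetic acid 23. Forward, a carbodiimide coupling has to acylate a hydrogen-bonded phenol.

**22 to 17 and 19.** After the phenol is masked as allyl ether 21, the bond from the aryl carbon (future coumarin C7) to the ether oxygen is cut, giving alcohol 17 and fluoroarene 19 (from 18). The O–CH2 bond is not chosen because its carbon is β-branched and flanked by the quaternary centre. At the aryl carbon the para formyl group makes fluoride displacement by alkoxide 20 feasible. The allyl group is chosen because zerovalent palladium removes it without acid or fluoride, so the TBS ether is safe.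

**17 to 13.** The C3–CH3 bond is cut to enol triflate 15, which comes from ketone 13 through potassium enolate 14. This places a carbonyl group at C3, from which the C3=C4 alkene can be fixed regiochemically, because kinetic deprotonation prefers the C4 methylene over the hindered C2 methine. The TMS ether (13, 16) keeps the aldol hydroxyl from retro-aldol cleavage and from sulfonylation and falls off under methanolysis that leaves TBS alone.

**13/12 to 10.** Two bonds at adjacent carbons are cut, C1–CH3 and C2–CH2OH, leading to enone 10 with the chain already on the β-carbon. Forward, a methyl-transfer organocopper reagent must add anti to the C5 substituent, and enolate 11 must take up a one-carbon aldehyde electrophile anti to the new axial methyl. This gives both new centres by substrate control from C5. The chain, not the methyl, is placed in the enone because the group added last ends trans to isopropenyl, and that group must be methyl.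

**10 to 6 and 7.** The C1–chain bond is cut. Grignard reagent 8, made from bromide 7, adds to the carbonyl of enone 6, and the tertiary allylic alcohol 9 is oxidised with 1,3-transposition. This moves the carbonyl to the future C3 and leaves the chain on the future C1.

**6 to 1 and 2.** The enone double bond is removed to give ketone 3 via silyl enol ether 5 and enolate 4, and the C5–isopropenyl bond is cut to cyclohexenone 1 and boronate 2. A rhodium-catalysed asymmetric conjugate addition sets the only stereocentre that is not derived from another one.

## Alternatives that were turned down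

**Alternative 1: desymmetrising enzymatic cyclopropanation.**
- Disconnection: the bond from C1 to the first chain carbon and the C1/C2 pair are traced to the cyclopropane-fused δ-lactone A1, and this to the achiral dienylmethyl diazoacetate A2, obtainable by Birch-type reduction of an aromatic precursor.
- Forward key step: an engineered haem protein (a myoglobin or cytochrome P450 variant) forms an iron carbene from A2 and delivers it to one of the two enantiotopic ring alkenes. The carbene carbon bonds to both alkene carbons and closes a cyclopropane and a six-membered lactone.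
- For it: one catalytic step creates the quaternary carbon and the neighbouring CH–CH2O centre from an achiral substrate and ties the oxymethyl arm and the first chain carbon cis, as the target requires.
- Against it: A1 has no substituent at C5, so isopropenyl would have to be introduced later at an allylic methylene with remote stereocontrol. The cyclopropane must be opened selectively at the bond to the ring methylene and not at the bond to the quaternary carbon. The chain is one carbon short, and the lactone must be taken apart into an alcohol for etherification and an acid-level chain. The enzymatic step is also outside established scope, since it needs a homoallylic tether, a trisubstituted ring alkene and discrimination of two enantiotopic alkenes.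
- Comparison: it is stronger in how much stereochemistry a single step creates and in atom economy. The chosen route sets only one centre catalytically, but with an established reaction, derives the other two by predictable substrate control, and installs every ring substituent in the ketone series, so no late C–H functionalisation is needed. Once the steps after A1 are counted, no saving in length is expected.

**Alternative 2: ortho-quinol acetate Diels–Alder and cleavage of the keto bridge.**
- Disconnection: the ring bonds C1–C2 and C5–C6 are cut, leading to bicyclo[2.2.2]octenone A3, from dienone A4 (an o-quinol acetate made by oxidative dearomatisation of a phenol) and methacrolein A5.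
- Forward key step: the diene of A4 adds A5 so that the carbon carrying methyl and formyl bonds next to the bridgehead beside the ketone. Oxidative cleavage of the α-acetoxy ketone bridge later leaves an acetyl group on C5 (to be methylenated) and a carboxyl carbon on C2 (to be reduced), cis by construction.
- For it: the carbocycle, the quaternary centre and all ring substituent carbons arrive in one step from cheap materials, and the cis relation of isopropenyl and oxymethyl needs no control. On ring construction it is more economical than the chosen route.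
- Against it: A4 is racemic and its stereocentre is destroyed on cleavage, so absolute configuration would need an enantioselective cycloaddition of a dimerisation-prone, electron-poor dienone with an electron-poor dienophile, which is not dependable. The configuration at C1 hangs on the endo/exo preference of an α-methyl enal, which is often weak. After A3 come bridge cleavage, methylenation of a methyl ketone beside an aldehyde and an acid, reduction, and a two-carbon homologation of a neopentyl aldehyde, all with protecting-group traffic.
- Comparison: the chosen route secures absolute configuration in its first step and relative configuration through chair-controlled additions.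

**Alternative 3: Ireland–Claisen ring contraction.**
- Disconnection: the ring C1–C2 bond is cut and the C3=C4 alkene moved back, leading from acid A6 to the 5,6-trans δ-lactone A7, which carries an (E)-alkenyl group on the carbinol carbon.
- Forward key step: the silyl ketene acetal of A7 rearranges through a boat transition state, forms C1–C2, shifts the alkene into the ring and opens the lactone to the carboxyl group on C1.
- For it: the concerted suprafacial shift passes C–O chirality to both C1 and C2. For the vicinal quaternary/tertiary pair this control is at least as strong as the conjugate addition–aldol pair used here.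
- Against it: A7 needs two stereocentres and a defined trisubstituted alkene before the key step, so the stereochemical work is moved and not saved. A6 bears the carboxyl directly on the quaternary carbon, so a two-carbon homologation at a neopentyl position follows. The boat transition state forming a quaternary centre from a tetrasubstituted ketene acetal is strained and may be slow.
- Comparison: overall it is longer. The chosen route offers three-carbon chain delivery in one Grignard step and a shorter path to alcohol 17.

Key step: step 14

Assumption: [Rh(cod)Cl]2 with (R)-BINAP is taken to deliver isopropenyl to cyclohexenone with the facial sense established for aryl and 1-alkenyl groups, giving the (R)-ketone. If the sense were opposite, (S)-BINAP would be used.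

## Route

Step 1
Reactants: 1 cyclohex-2-en-1-one; 2 isopropenylboronic acid pinacol ester
Product: 3 (R)-3-(prop-1-en-2-yl)cyclohexan-1-one
Conditions: [Rh(cod)Cl]2 (2.5 mol %), (R)-BINAP (6 mol %), aq. KOH, 1,4-dioxane/H2O (10:1), 40 °C
Reagents that add atoms: none
Why: Hayashi–Miyaura asymmetric conjugate addition: the alkenyl group passes from boron to a rhodium hydroxide, the enone inserts into the Rh–C bond inside the chiral pocket of the diphosphine, and water releases the ketone. The ligand alone sets the stereocentre that becomes C5 of the target.

Step 2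
Reactants: 3 (R)-3-(prop-1-en-2-yl)cyclohexan-1-one
Product: 5 (R)-trimethyl{[5-(prop-1-en-2-yl)cyclohex-1-en-1-yl]oxy}silane, via lithium enolate 4 (not isolated)
Conditions: LiN(iPr)2, THF, −78 °C; then Me3SiCl, Et3N, −78 °C to 25 °C
Reagents that add atoms: chlorotrimethylsilane, C[Si](C)(C)Cl
Why: Kinetic enolisation: the amide base should take the axial proton of the unhindered α-methylene remote from the isopropenyl-bearing carbon in preference to the α-methylene next to it, and O-silylation freezes this regiochemistry. The stereocentre is β to the carbonyl and is not affected.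

Step 3
Reactants: 5 (R)-trimethyl{[5-(prop-1-en-2-yl)cyclohex-1-en-1-yl]oxy}silane
Product: 6 (R)-5-(prop-1-en-2-yl)cyclohex-2-en-1-one
Conditions: Pd(OAc)2 (10 mol %), O2 (1 atm), DMSO, 25 °C
Reagents that add atoms: none
Why: Saegusa–Ito oxidation: divalent palladium adds to the enol silane, β-hydride elimination places the alkene on the side fixed in step 2, and oxygen returns the palladium to the divalent state. The isolated isopropenyl group is not engaged.

Step 4
Reactants: 6 (R)-5-(prop-1-en-2-yl)cyclohex-2-en-1-one; 7 (3-bromopropoxy)(tert-butyl)dimethylsilane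
Product: 9 (5R)-1-{3-[(tert-butyldimethylsilyl)oxy]propyl}-5-(prop-1-en-2-yl)cyclohex-2-en-1-ol, via Grignard reagent 8 (not isolated)
Conditions: 7, Mg, THF, 40 °C; then CeCl3, THF, −78 °C; then 6, −78 to 0 °C; aq. NH4Cl
Reagents that add atoms: none
Why: 1,2-Addition of a primary alkyl Grignard reagent to the enone carbonyl, with CeCl3 suppressing enolisation and conjugate addition. The carbinol centre forms as a mixture, which does not matter because it becomes sp2 in step 5.

Step 5
Reactants: 9 (5R)-1-{3-[(tert-butyldimethylsilyl)oxy]propyl}-5-(prop-1-en-2-yl)cyclohex-2-en-1-ol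
Product: 10 (S)-3-{3-[(tert-butyldimethylsilyl)oxy]propyl}-5-(prop-1-en-2-yl)cyclohex-2-en-1-one
Conditions: [C5H5NH][CrO3Cl] (2 equiv), NaOAc, 4 Å molecular sieves, CH2Cl2, 25 °C
Reagents that add atoms: pyridinium chlorochromate, [O-][Cr](=O)(=O)Cl.c1cc[nH+]cc1
Why: Babler–Dauben oxidative transposition: the tertiary allylic chromate ester undergoes a [3,3] shift to the secondary allylic chromate, which is oxidised to the enone, so the chain ends on the β-carbon and the carbonyl two carbons away. NaOAc buffers the medium for the silyl ether; the descriptor changes from R to S only through the priority rules.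

Step 6
Reactants: 10 (S)-3-{3-[(tert-butyldimethylsilyl)oxy]propyl}-5-(prop-1-en-2-yl)cyclohex-2-en-1-one
Product: 12 (2S,3R,5S)-3-{3-[(tert-butyldimethylsilyl)oxy]propyl}-2-(hydroxymethyl)-3-methyl-5-(prop-1-en-2-yl)cyclohexan-1-one, via lithium enolate 11 (not isolated)
Conditions: Me2CuLi (from MeLi and CuI), Et2O, −78 to 0 °C; then CH2O (monomer, gas), −78 °C; aq. NH4Cl
Reagents that add atoms: lithium dimethylcuprate, [Li+].C[Cu-]C; formaldehyde, C=O
Why: Tandem conjugate addition–aldol: the cuprate adds axially to the β-carbon anti to the pseudo-equatorial isopropenyl group, which makes the quaternary centre with methyl trans to isopropenyl. The enolate is then hydroxymethylated antiperiplanar to the now axial methyl group (chair-like attack), so CH2OH ends cis to the chain and to isopropenyl, as in the target.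

Step 7
Reactants: 12 (2S,3R,5S)-3-{3-[(tert-butyldimethylsilyl)oxy]propyl}-2-(hydroxymethyl)-3-methyl-5-(prop-1-en-2-yl)cyclohexan-1-one
Product: 13 (2S,3R,5S)-3-{3-[(tert-butyldimethylsilyl)oxy]propyl}-3-methyl-5-(prop-1-en-2-yl)-2-{[(trimethylsilyl)oxy]methyl}cyclohexan-1-one
Conditions: Me3SiCl, imidazole, CH2Cl2, 0 °C
Reagents that add atoms: chlorotrimethylsilane, C[Si](C)(C)Cl
Why: O-Silylation of the primary aldol hydroxyl under buffered conditions. It blocks retro-aldol cleavage and O-sulfonylation in step 8 and is labile enough to be removed after step 9 without touching the TBS ether.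

Step 8
Reactants: 13 (2S,3R,5S)-3-{3-[(tert-butyldimethylsilyl)oxy]propyl}-3-methyl-5-(prop-1-en-2-yl)-2-{[(trimethylsilyl)oxy]methyl}cyclohexan-1-one
Product: 15 (3S,5R,6S)-5-{3-[(tert-butyldimethylsilyl)oxy]propyl}-5-methyl-3-(prop-1-en-2-yl)-6-{[(trimethylsilyl)oxy]methyl}cyclohex-1-en-1-yl trifluoromethanesulfonate, via potassium enolate 14 (not isolated)
Conditions: KN(SiMe3)2, THF, −78 °C; then PhNTf2, −78 to 0 °C
Reagents that add atoms: N-phenylbis(trifluoromethanesulfonimide), O=S(=O)(N(c1ccccc1)S(=O)(=O)C(F)(F)F)C(F)(F)F
Why: Kinetic deprotonation takes the secondary α-methylene, not the tertiary α-CH flanked by the quaternary carbon, and O-sulfonylation of the enolate gives the enol triflate with the double bond in the C3=C4 position of the target. The C2 centre is never enolised and keeps its configuration.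

Step 9
Reactants: 15 (3S,5R,6S)-5-{3-[(tert-butyldimethylsilyl)oxy]propyl}-5-methyl-3-(prop-1-en-2-yl)-6-{[(trimethylsilyl)oxy]methyl}cyclohex-1-en-1-yl trifluoromethanesulfonate
Product: 17 [(1R,4S,6R)-6-{3-[(tert-butyldimethylsilyl)oxy]propyl}-2,6-dimethyl-4-(prop-1-en-2-yl)cyclohex-2-en-1-yl]methanol, via trimethylsilyl ether 16 (not isolated)
Conditions: MeMgBr, Fe(acac)3 (10 mol %), THF/N-methylpyrrolidinone, −30 to 0 °C; then K2CO3, MeOH, 25 °C
Reagents that add atoms: methylmagnesium bromide, C[Mg]Br
Why: Iron-catalysed Kumada-type cross-coupling of an alkenyl triflate with a methyl Grignard reagent, which is fast at low temperature and tolerates silyl ethers and isolated alkenes. Methanolysis with K2CO3 then cleaves only the trimethylsilyl ether.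

Step 10
Reactants: 18 4-fluoro-2-hydroxybenzaldehyde
Product: 19 4-fluoro-2-(prop-2-en-1-yloxy)benzaldehyde
Conditions: allyl bromide, K2CO3, DMF, 25 °C
Reagents that add atoms: allyl bromide, C=CCBr
Why: Williamson O-alkylation of the phenoxide. The allyl group masks the phenol, whose anion would deactivate the ring toward substitution, and can later be removed without acid or fluoride.

Step 11
Reactants: 17 [(1R,4S,6R)-6-{3-[(tert-butyldimethylsilyl)oxy]propyl}-2,6-dimethyl-4-(prop-1-en-2-yl)cyclohex-2-en-1-yl]methanol; 19 4-fluoro-2-(prop-2-en-1-yloxy)benzaldehyde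
Product: 21 4-{[(1R,4S,6R)-6-{3-[(tert-butyldimethylsilyl)oxy]propyl}-2,6-dimethyl-4-(prop-1-en-2-yl)cyclohex-2-en-1-yl]methoxy}-2-(prop-2-en-1-yloxy)benzaldehyde, via sodium alkoxide 20 (not isolated)
Conditions: NaH, DMF, 0 °C; then 19, 0 to 25 °C
Reagents that add atoms: none
Why: Nucleophilic aromatic substitution: the alkoxide attacks the carbon para to the formyl group, the Meisenheimer anion is stabilised by the aldehyde, and fluoride leaves. The C–O bond is formed at the aryl carbon, so the hindered β-branched methylene never has to act as an electrophile.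

Step 12
Reactants: 21 4-{[(1R,4S,6R)-6-{3-[(tert-butyldimethylsilyl)oxy]propyl}-2,6-dimethyl-4-(prop-1-en-2-yl)cyclohex-2-en-1-yl]methoxy}-2-(prop-2-en-1-yloxy)benzaldehyde
Product: 22 4-{[(1R,4S,6R)-6-{3-[(tert-butyldimethylsilyl)oxy]propyl}-2,6-dimethyl-4-(prop-1-en-2-yl)cyclohex-2-en-1-yl]methoxy}-2-hydroxybenzaldehyde
Conditions: Pd(PPh3)4 (5 mol %), K2CO3, MeOH, 25 °C
Reagents that add atoms: none
Why: Tsuji–Trost-type deallylation: zerovalent palladium ionises the aryl allyl ether to a π-allyl complex and the phenoxide, and methoxide takes up the allyl unit. The silyl ether, the aldehyde and the unactivated alkenes are inert.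

Step 13
Reactants: 22 4-{[(1R,4S,6R)-6-{3-[(tert-butyldimethylsilyl)oxy]propyl}-2,6-dimethyl-4-(prop-1-en-2-yl)cyclohex-2-en-1-yl]methoxy}-2-hydroxybenzaldehyde; 23 2-(diethoxyphosphoryl)acetic acid
Product: 24 5-{[(1R,4S,6R)-6-{3-[(tert-butyldimethylsilyl)oxy]propyl}-2,6-dimethyl-4-(prop-1-en-2-yl)cyclohex-2-en-1-yl]methoxy}-2-formylphenyl 2-(diethoxyphosphoryl)acetate
Conditions: N,N'-dicyclohexylcarbodiimide, 4-(dimethylamino)pyridine (5 mol %), CH2Cl2, 0 °C
Reagents that add atoms: none
Why: Steglich esterification of the hydrogen-bonded phenol through the O-acylisourea and the acylpyridinium ion. Any ring closure that already starts under the basic catalyst only anticipates step 14.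

Step 14
Reactants: 24 5-{[(1R,4S,6R)-6-{3-[(tert-butyldimethylsilyl)oxy]propyl}-2,6-dimethyl-4-(prop-1-en-2-yl)cyclohex-2-en-1-yl]methoxy}-2-formylphenyl 2-(diethoxyphosphoryl)acetate
Product: 25 7-{[(1R,4S,6R)-6-{3-[(tert-butyldimethylsilyl)oxy]propyl}-2,6-dimethyl-4-(prop-1-en-2-yl)cyclohex-2-en-1-yl]methoxy}-2H-chromen-2-one
Conditions: LiCl, 1,8-diazabicyclo[5.4.0]undec-7-ene, MeCN, 0 to 25 °C
Reagents that add atoms: none
Why: Lithium binds the phosphoryl and ester carbonyl oxygens of 24 and so acidifies the P–CH2–C(=O) protons enough for the amidine base to remove one (Masamune–Roush variant of the Horner–Wadsworth–Emmons reaction). The stabilised carbanion adds to the ortho formyl carbon in a 6-(enolendo)-exo-trig closure that forms the coumarin C3–C4 bond and a six-membered ring. The lithium alkoxide at C4 then closes onto phosphorus to a ring-fused oxaphosphetane, whose syn cycloreversion expels diethyl phosphate and leaves the C3=C4 double bond, necessarily cis inside the pyranone. The closest known reaction type is the intramolecular olefination of O-(phosphonoacetyl)salicylaldehydes, together with the related Knoevenagel-type annulations of O-acylsalicylaldehydes to coumarins. No stereocentre is created, the transient centres at C3 and C4 vanish on elimination, and the three ring stereocentres are safe from the base because none is α to a carbonyl group. The selectivity needed is chemoselectivity: olefination must outrun cleavage of the activated aryl ester and dehydration pathways that would keep phosphorus on C3. It is secured by the absence of any external oxygen nucleophile, by the proximity of the aldehyde, and by the affinity of the lithium alkoxide for phosphorus in an aprotic medium; a trans adduct that cannot reach phosphorus can revert or epimerise at the acidic C3 position and drain through the cis adduct.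

Step 15
Reactants: 25 7-{[(1R,4S,6R)-6-{3-[(tert-butyldimethylsilyl)oxy]propyl}-2,6-dimethyl-4-(prop-1-en-2-yl)cyclohex-2-en-1-yl]methoxy}-2H-chromen-2-one
Product: 26 7-{[(1R,4S,6R)-6-(3-hydroxypropyl)-2,6-dimethyl-4-(prop-1-en-2-yl)cyclohex-2-en-1-yl]methoxy}-2H-chromen-2-one
Conditions: Bu4NF, AcOH, THF, 25 °C
Reagents that add atoms: none
Why: Fluoride-induced cleavage of the primary silyl ether. Acetic acid buffers the fluoride so that the coumarin lactone is not opened.

Step 16
Reactants: 26 7-{[(1R,4S,6R)-6-(3-hydroxypropyl)-2,6-dimethyl-4-(prop-1-en-2-yl)cyclohex-2-en-1-yl]methoxy}-2H-chromen-2-one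
Product: 28 3-[(1R,2R,5S)-1,3-dimethyl-2-{[(2-oxo-2H-chromen-7-yl)oxy]methyl}-5-(prop-1-en-2-yl)cyclohex-3-en-1-yl]propanoic acid, via aldehyde 27 (not isolated)
Conditions: TEMPO (20 mol %), PhI(OAc)2 (2.2 equiv), MeCN/H2O (1:1), 25 °C
Reagents that add atoms: water, O
Why: Nitroxyl-catalysed oxidation: the oxoammonium ion oxidises the alcohol to aldehyde 27, whose hydrate is oxidised again to the acid. This reagent pair leaves isolated alkenes, the aryl ether and the coumarin alone.

## Compound list

1 | cyclohex-2-en-1-one | O=C1C=CCCC1 | starting material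
2 | 4,4,5,5-tetramethyl-2-(prop-1-en-2-yl)-1,3,2-dioxaborolane (isopropenylboronic acid pinacol ester) | CC(=C)B1OC(C)(C)C(C)(C)O1 | starting material
3 | (R)-3-(prop-1-en-2-yl)cyclohexan-1-one | C=C(C)[C@H]1CC(=O)CCC1 | intermediate
4 | lithium (R)-5-(prop-1-en-2-yl)cyclohex-1-en-1-olate (formed in situ) | C=C(C)[C@H]1CC([O-])=CCC1.[Li+] | intermediate
5 | (R)-trimethyl{[5-(prop-1-en-2-yl)cyclohex-1-en-1-yl]oxy}silane | C=C(C)[C@H]1CC(O[Si](C)(C)C)=CCC1 | intermediate
6 | (R)-5-(prop-1-en-2-yl)cyclohex-2-en-1-one | C=C(C)[C@H]1CC(=O)C=CC1 | intermediate
7 | (3-bromopropoxy)(tert-butyl)dimethylsilane | BrCCCO[Si](C)(C)C(C)(C)C | starting material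
8 | {3-[(tert-butyldimethylsilyl)oxy]propyl}magnesium bromide (formed in situ) | Br[Mg]CCCO[Si](C)(C)C(C)(C)C | intermediate
9 | (5R)-1-{3-[(tert-butyldimethylsilyl)oxy]propyl}-5-(prop-1-en-2-yl)cyclohex-2-en-1-ol (both C1 epimers) | C=C(C)[C@H]1CC(O)(CCCO[Si](C)(C)C(C)(C)C)C=CC1 | intermediate
10 | (S)-3-{3-[(tert-butyldimethylsilyl)oxy]propyl}-5-(prop-1-en-2-yl)cyclohex-2-en-1-one | C=C(C)[C@@H]1CC(=O)C=C(CCCO[Si](C)(C)C(C)(C)C)C1 | intermediate
11 | lithium (3R,5S)-3-{3-[(tert-butyldimethylsilyl)oxy]propyl}-3-methyl-5-(prop-1-en-2-yl)cyclohex-1-en-1-olate (formed in situ) | C=C(C)[C@@H]1CC([O-])=C[C@](C)(CCCO[Si](C)(C)C(C)(C)C)C1.[Li+] | intermediate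
12 | (2S,3R,5S)-3-{3-[(tert-butyldimethylsilyl)oxy]propyl}-2-(hydroxymethyl)-3-methyl-5-(prop-1-en-2-yl)cyclohexan-1-one | C=C(C)[C@@H]1CC(=O)[C@H](CO)[C@](C)(CCCO[Si](C)(C)C(C)(C)C)C1 | intermediate
13 | (2S,3R,5S)-3-{3-[(tert-butyldimethylsilyl)oxy]propyl}-3-methyl-5-(prop-1-en-2-yl)-2-{[(trimethylsilyl)oxy]methyl}cyclohexan-1-one | C=C(C)[C@@H]1CC(=O)[C@H](CO[Si](C)(C)C)[C@](C)(CCCO[Si](C)(C)C(C)(C)C)C1 | intermediate
14 | potassium (3S,5R,6S)-5-{3-[(tert-butyldimethylsilyl)oxy]propyl}-5-methyl-3-(prop-1-en-2-yl)-6-{[(trimethylsilyl)oxy]methyl}cyclohex-1-en-1-olate (formed in situ) | C=C(C)[C@@H]1C=C([O-])[C@H](CO[Si](C)(C)C)[C@](C)(CCCO[Si](C)(C)C(C)(C)C)C1.[K+] | intermediate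
15 | (3S,5R,6S)-5-{3-[(tert-butyldimethylsilyl)oxy]propyl}-5-methyl-3-(prop-1-en-2-yl)-6-{[(trimethylsilyl)oxy]methyl}cyclohex-1-en-1-yl trifluoromethanesulfonate | C=C(C)[C@@H]1C=C(OS(=O)(=O)C(F)(F)F)[C@H](CO[Si](C)(C)C)[C@](C)(CCCO[Si](C)(C)C(C)(C)C)C1 | intermediate
16 | tert-butyl{3-[(1R,2R,5S)-1,3-dimethyl-5-(prop-1-en-2-yl)-2-{[(trimethylsilyl)oxy]methyl}cyclohex-3-en-1-yl]propoxy}dimethylsilane (formed in situ) | C=C(C)[C@@H]1C=C(C)[C@H](CO[Si](C)(C)C)[C@](C)(CCCO[Si](C)(C)C(C)(C)C)C1 | intermediate
17 | [(1R,4S,6R)-6-{3-[(tert-butyldimethylsilyl)oxy]propyl}-2,6-dimethyl-4-(prop-1-en-2-yl)cyclohex-2-en-1-yl]methanol | C=C(C)[C@@H]1C=C(C)[C@H](CO)[C@](C)(CCCO[Si](C)(C)C(C)(C)C)C1 | intermediate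
18 | 4-fluoro-2-hydroxybenzaldehyde | O=Cc1ccc(F)cc1O | starting material
19 | 4-fluoro-2-(prop-2-en-1-yloxy)benzaldehyde | O=Cc1ccc(F)cc1OCC=C | intermediate
20 | sodium [(1R,4S,6R)-6-{3-[(tert-butyldimethylsilyl)oxy]propyl}-2,6-dimethyl-4-(prop-1-en-2-yl)cyclohex-2-en-1-yl]methanolate (formed in situ) | C=C(C)[C@@H]1C=C(C)[C@H](C[O-])[C@](C)(CCCO[Si](C)(C)C(C)(C)C)C1.[Na+] | intermediate
21 | 4-{[(1R,4S,6R)-6-{3-[(tert-butyldimethylsilyl)oxy]propyl}-2,6-dimethyl-4-(prop-1-en-2-yl)cyclohex-2-en-1-yl]methoxy}-2-(prop-2-en-1-yloxy)benzaldehyde | C=C(C)[C@@H]1C=C(C)[C@H](COc2ccc(C=O)c(OCC=C)c2)[C@](C)(CCCO[Si](C)(C)C(C)(C)C)C1 | intermediate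
22 | 4-{[(1R,4S,6R)-6-{3-[(tert-butyldimethylsilyl)oxy]propyl}-2,6-dimethyl-4-(prop-1-en-2-yl)cyclohex-2-en-1-yl]methoxy}-2-hydroxybenzaldehyde | C=C(C)[C@@H]1C=C(C)[C@H](COc2ccc(C=O)c(O)c2)[C@](C)(CCCO[Si](C)(C)C(C)(C)C)C1 | intermediate
23 | 2-(diethoxyphosphoryl)acetic acid (diethylphosphonoacetic acid) | CCOP(=O)(CC(=O)O)OCC | starting material
24 | 5-{[(1R,4S,6R)-6-{3-[(tert-butyldimethylsilyl)oxy]propyl}-2,6-dimethyl-4-(prop-1-en-2-yl)cyclohex-2-en-1-yl]methoxy}-2-formylphenyl 2-(diethoxyphosphoryl)acetate | C=C(C)[C@@H]1C=C(C)[C@H](COc2ccc(C=O)c(OC(=O)CP(=O)(OCC)OCC)c2)[C@](C)(CCCO[Si](C)(C)C(C)(C)C)C1 | intermediate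
25 | 7-{[(1R,4S,6R)-6-{3-[(tert-butyldimethylsilyl)oxy]propyl}-2,6-dimethyl-4-(prop-1-en-2-yl)cyclohex-2-en-1-yl]methoxy}-2H-chromen-2-one | C=C(C)[C@@H]1C=C(C)[C@H](COc2ccc3ccc(=O)oc3c2)[C@](C)(CCCO[Si](C)(C)C(C)(C)C)C1 | intermediate
26 | 7-{[(1R,4S,6R)-6-(3-hydroxypropyl)-2,6-dimethyl-4-(prop-1-en-2-yl)cyclohex-2-en-1-yl]methoxy}-2H-chromen-2-one | C=C(C)[C@@H]1C=C(C)[C@H](COc2ccc3ccc(=O)oc3c2)[C@](C)(CCCO)C1 | intermediate
27 | 3-[(1R,2R,5S)-1,3-dimethyl-2-{[(2-oxo-2H-chromen-7-yl)oxy]methyl}-5-(prop-1-en-2-yl)cyclohex-3-en-1-yl]propanal (formed in situ) | C=C(C)[C@@H]1C=C(C)[C@H](COc2ccc3ccc(=O)oc3c2)[C@](C)(CCC=O)C1 | intermediate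
28 | 3-[(1R,2R,5S)-1,3-dimethyl-2-{[(2-oxo-2H-chromen-7-yl)oxy]methyl}-5-(prop-1-en-2-yl)cyclohex-3-en-1-yl]propanoic acid | C=C(C)[C@@H]1C=C(C)[C@H](COc2ccc3ccc(=O)oc3c2)[C@](C)(CCC(=O)O)C1 | target

## Step count and least certain steps

Total step count: 16. Longest linear sequence: 15 steps (steps 1–9 and 11–16, from cyclohexenone 1); step 10 is a one-step branch.

**Step 14 (key step).** The phosphonate anion may fail to olefinate cleanly. The activated aryl ester can be cleaved (by adventitious water, or by loss of the phenoxide through a ketene), or the aldol adduct can dehydrate with phosphorus retained on C3 instead of collapsing through the oxaphosphetane. Fallback, from 22 back to 25: intermolecular Wittig olefination of salicylaldehyde 22 with Ph3P=CHCO2Et (toluene, 80 °C) gives ethyl (E)-3-[2-hydroxy-4-(terpenylmethoxy)phenyl]prop-2-enoate F1. Irradiation at 365 nm isomerises the cinnamate, and the Z isomer lactonises spontaneously with loss of ethanol to 25. The ring is then closed by C–O bond formation after the alkene is made, not by the olefination itself.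

**Step 2.** Regiocontrol of the kinetic enolisation may be insufficient. Deprotonation on the side of the isopropenyl-bearing carbon leads after oxidation to an achiral conjugated dienone, so material and the stereocentre are lost. Fallback, from 3 back to 6: acylation of ketone 3 under equilibrating conditions (NaH, diallyl carbonate, THF, reflux) should go to the α-carbon remote from the substituent, because the alternative β-keto ester enolate suffers allylic strain, and gives allyl (4R)-2-oxo-4-(prop-1-en-2-yl)cyclohexane-1-carboxylate F2. Palladium-catalysed decarboxylation–dehydrogenation of this allyl β-keto ester (Pd(OAc)2, PPh3, MeCN, 80 °C) then gives enone 6 with the double bond fixed by the position of the ester.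

**Step 6.** Conjugate addition to the β,β-disubstituted enone may be sluggish, and the cuprate-derived enolate may be captured poorly. Proton transfer, multiple hydroxymethylation, retro-aldol cleavage or dehydration on work-up, or incomplete facial control at C2 would all lower the return. Fallback, from 10 back to 12: the conjugate addition is run with Me2CuLi and Me3SiCl (THF, −78 °C) to isolate the silyl enol ether tert-butyldimethyl{3-[(1R,5S)-1-methyl-5-(prop-1-en-2-yl)-3-[(trimethylsilyl)oxy]cyclohex-2-en-1-yl]propoxy}silane F3. A Mukaiyama aldol reaction with aqueous formaldehyde and catalytic Yb(OTf)3 (THF, 25 °C) then installs the hydroxymethyl group under the same axial-methyl control and gives 12.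

**Step 11.** Substitution by the hindered alkoxide may be slow enough for reversible addition to the aldehyde and hydride transfer from the alkoxide to the aldehyde to compete. Fallback, from 17 back to 22: Mitsunobu etherification of alcohol 17 with 2,4-dihydroxybenzaldehyde (PPh3, diisopropyl azodicarboxylate, THF) takes place at the free 4-hydroxyl, because the 2-hydroxyl is tied up by hydrogen bonding to the formyl group, and gives 22 directly. The ether bond is then formed at the alkyl carbon, steps 10 and 12 are not needed, and no new compound arises (F0).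

## Further compounds

F1 | step 14 | ethyl (E)-3-[4-{[(1R,4S,6R)-6-{3-[(tert-butyldimethylsilyl)oxy]propyl}-2,6-dimethyl-4-(prop-1-en-2-yl)cyclohex-2-en-1-yl]methoxy}-2-hydroxyphenyl]prop-2-enoate | C=C(C)[C@@H]1C=C(C)[C@H](COc2ccc(/C=C/C(=O)OCC)c(O)c2)[C@](C)(CCCO[Si](C)(C)C(C)(C)C)C1
F2 | step 2 | allyl (4R)-2-oxo-4-(prop-1-en-2-yl)cyclohexane-1-carboxylate (C1 epimers and enol form) | C=C(C)[C@H]1CC(=O)C(C(=O)OCC=C)CC1
F3 | step 6 | tert-butyldimethyl{3-[(1R,5S)-1-methyl-5-(prop-1-en-2-yl)-3-[(trimethylsilyl)oxy]cyclohex-2-en-1-yl]propoxy}silane | C=C(C)[C@@H]1CC(O[Si](C)(C)C)=C[C@](C)(CCCO[Si](C)(C)C(C)(C)C)C1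
F0 | step 11 | none | none
A1 | alternative 1 | tricyclic cyclopropane-fused δ-lactone retaining the ring C3=C4 alkene | C1C=C(C)[C@@H]2COC(=O)[C@@H]3[C@H]1[C@]23C
A2 | alternative 1 | (2,6-dimethylcyclohexa-2,5-dien-1-yl)methyl 2-diazoacetate | CC1=CCC=C(C)C1COC(=O)C=[N+]=[N-]
A3 | alternative 2 | 3-acetoxy-3,6,7-trimethyl-2-oxobicyclo[2.2.2]oct-5-ene-7-carbaldehyde (formyl on the keto-bridge side) | C[C@]1(OC(C)=O)[C@@H]2C=C(C)[C@H](C1=O)[C@](C)(C=O)C2
A4 | alternative 2 | 6-acetoxy-3,6-dimethylcyclohexa-2,4-dien-1-one (racemic) | CC1=CC(=O)C(C)(OC(C)=O)C=C1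
A5 | alternative 2 | methacrolein (2-methylprop-2-enal) | CC(=C)C=O
A6 | alternative 3 | (1R,2S,5S)-2-{[(tert-butyldimethylsilyl)oxy]methyl}-1,3-dimethyl-5-(prop-1-en-2-yl)cyclohex-3-ene-1-carboxylic acid | C=C(C)[C@@H]1C=C(C)[C@H](CO[Si](C)(C)C(C)(C)C)[C@](C)(C(=O)O)C1
A7 | alternative 3 | (5R,6S)-6-[(E)-4-{[tert-butyldimethylsilyl]oxy}but-2-en-2-yl]-3-methyl-5-(prop-1-en-2-yl)oxan-2-one (5,6-trans; C3 unspecified) | CC1C[C@H](C(C)=C)[C@@H](/C(C)=C/CO[Si](C)(C)C(C)(C)C)OC1=O
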